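**Plan** (atom labels are those of the decahydroquinoline target: N1, C2–C8a, side chain C1'–C8')
1. Retrosynthetic cuts, in order: the C3–O acyl bond; C3–O and C2–CH3 (back to an N-Boc cis-octahydroquinolin-2-one); N1–C2 and N1–C8a (lactam from a δ-keto ester and ammonia); C4–C4a together with C5–C1'; last, C3'–C4' of the side chain.
2. Enabling feature: in the carbocycle the chain-bearing C5 is β to the nitrogen-bearing C8a, and C4a between them carries C4. C8a, C4a and C5 are therefore the carbonyl, α and β carbons of cyclohex-2-enone; C1' arrives as a Grignard carbon and C4–C3–C2 as an acrylate.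
3. Forward order: the side-chain Grignard reagent is built from (R)-2-propyloxirane and allylmagnesium bromide. One three-component coupling joins it to the purchased carbocycle and to an α-silyl acrylate (the silicon keeps the trapping to a single addition). The nitrogen ring then closes by lactamisation, and the C2 methyl, the C3 oxygen and the dienoate follow.
4. Stereochemistry: C5' from the epoxide; C5 from the copper/ferrocenyl diphosphine catalyst; C4a and C8a from hydrogenation of the C4a=C8a enamide on the face away from the C5 chain (H4a, H5, H8a cis); C2 and C3 from syn hydroboration on the convex face (H2 and O3 cis to H8a, methyl trans to oxygen).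

Key step: step 7

Assumption: compounds 1, 9 and 24 are bought, and of the two commercial antipodes of the ferrocenyl diphosphine the one that delivers the alkyl group to the Si face of C3 of cyclohex-2-enone (S at C5) is used, as fixed by one calibration run with 8.

**Route**

Step 1
Reactants: 1 (R)-2-propyloxirane; 2 allylmagnesium bromide
Product: 3 (R)-oct-1-en-5-ol
Conditions: CuI (10 mol %), THF–Et2O, −30 → 0 °C; aq. NH4Cl
Reagents that add atoms: none
Why: Copper-catalysed SN2 opening of the terminal epoxide by the allyl Grignard reagent takes place at the unsubstituted carbon, so the carbinol stereocentre (the future C5') is carried over unchanged from 1.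

Step 2
Reactants: 3 (R)-oct-1-en-5-ol
Product: 4 (R)-5-(tert-butyldimethylsilyloxy)oct-1-ene
Conditions: TBSCl, imidazole, DMF, rt
Reagents that add atoms: tert-butyldimethylsilyl chloride, CC(C)(C)[Si](C)(C)Cl
Why: Imidazole-promoted silylation of a secondary alcohol is routine, and the TBS ether is inert to the Grignard, enolate, organozinc and borane reagents ahead while falling to aqueous acid at the end.

Step 3
Reactants: 4 (R)-5-(tert-butyldimethylsilyloxy)oct-1-ene
Product: 6 (R)-5-(tert-butyldimethylsilyloxy)octan-1-ol, via B-alkyl-9-BBN adduct 5 (not isolated)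
Conditions: 9-BBN (9-borabicyclo[3.3.1]nonane), THF, 0 °C → rt; then NaOH, H2O2, H2O, 0 °C → rt
Reagents that add atoms: hydrogen peroxide, OO
Why: Hydroboration–oxidation with the bulky 9-BBN places boron on the terminal carbon of the monosubstituted alkene and alkaline peroxide replaces it by hydroxyl, conditions a secondary TBS ether tolerates.

Step 4
Reactants: 6 (R)-5-(tert-butyldimethylsilyloxy)octan-1-ol
Product: 7 (R)-1-bromo-5-(tert-butyldimethylsilyloxy)octane
Conditions: CBr4, PPh3, CH2Cl2, 0 °C → rt
Reagents that add atoms: carbon tetrabromide, BrC(Br)(Br)Br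
Why: The Appel reaction turns the primary alcohol into the bromide through an alkoxyphosphonium ion under neutral conditions that do not touch the silyl ether.

Step 5
Reactants: 7 (R)-1-bromo-5-(tert-butyldimethylsilyloxy)octane
Product: 8 [(5R)-5-(tert-butyldimethylsilyloxy)octyl]magnesium bromide (titrated Et2O solution)
Conditions: Mg turnings (I2 crystal), Et2O, reflux
Reagents that add atoms: magnesium, [Mg]
Why: Magnesium insertion into an unhindered primary alkyl bromide in Et2O, the solvent the copper catalysis of step 7 requires, gives the Grignard reagent, the δ-silyloxy group being neither a leaving group nor an electrophile.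

Step 6
Reactants: 9 (1-bromovinyl)trimethylsilane
Product: 11 methyl 2-(trimethylsilyl)acrylate, via vinyl Grignard reagent 10 (not isolated)
Conditions: Mg, THF, reflux; then added to ClCO2Me (3 equiv), THF, −78 °C
Reagents that add atoms: methyl chloroformate, COC(=O)Cl
Why: Magnesium insertion into the vinylic C–Br bond and acylation of the Grignard reagent by inverse addition to excess chloroformate at −78 °C (so that the ester is not attacked a second time) give the distillable α-silyl acrylate.

Step 7
Reactants: 8 [(5R)-5-(tert-butyldimethylsilyloxy)octyl]magnesium bromide; 12 cyclohex-2-en-1-one; 11 methyl 2-(trimethylsilyl)acrylate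
Product: 15 methyl 3-[(1R,2S)-2-[(5R)-5-(tert-butyldimethylsilyloxy)octyl]-6-oxocyclohexyl]propanoate (trans keto ester), via bromomagnesium enolate 13 (not isolated), via silyl adduct 14 (not isolated)
Conditions: CuBr·SMe2 (5 mol %), 1-[(dimethylamino)[2-(diphenylphosphino)phenyl]methyl]-2-(diphenylphosphino)ferrocene (6 mol %, antipode as assumed), 12 (1.05 equiv), Et2O, −60 °C, 8 added over 1 h; then THF, 11 (1.2 equiv), −78 → 0 °C; aq. NH4Cl; then KF, MeOH, rt
Reagents that add atoms: none
Why: Transmetallation of 8 to the monovalent copper bromide–diphosphine complex gives a chiral alkylcopper species that binds the enone as a π-complex and, by oxidative addition and reductive elimination, forms C5–C1' on the Si face of the β-carbon, leaving bromomagnesium enolate 13 with its double bond fixed between C4a and C8a. Enolate 13 then adds through C4a to the β-carbon of 11 (Michael addition, C4–C4a), and the fluoride/methanol work-up protodesilylates the α-silyl ester 14 to 15. The closest known reactions are the copper/ferrocenyl diphosphine-catalysed addition of primary alkyl Grignard reagents to cyclohex-2-enone and the trapping of conjugate-addition enolates by α-silyl Michael acceptors. No ring closes in this step. C5 is set by the catalyst alone, the C5' silyloxy centre being too remote to interfere, and C4a forms trans to the C5 chain by approach anti to it, a centre that step 8 erases. The step needs 1,4- over 1,2-addition (slow addition of 8 to the copper catalyst, no Grignard reagent left when 11 enters), C4a over C8 regiochemistry (the enolate is formed regiodefined and is kept cold so that it does not equilibrate) and a single Michael addition (the hindered, silicon-stabilised adduct enolate should not add to a second acceptor).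

Step 8
Reactants: 15 methyl 3-[(1R,2S)-2-[(5R)-5-(tert-butyldimethylsilyloxy)octyl]-6-oxocyclohexyl]propanoate
Product: 16 (5S)-5-[(5R)-5-(tert-butyldimethylsilyloxy)octyl]-3,4,5,6,7,8-hexahydroquinolin-2(1H)-one
Conditions: NH4OAc (10 equiv), AcOH (0.5 equiv), toluene, reflux, Dean–Stark
Reagents that add atoms: ammonium acetate, CC(=O)[O-].[NH4+]
Why: Condensation of the ketone with ammonia to the enamine and intramolecular aminolysis of the methyl ester (six-membered lactamisation) give the bicyclic enamide, drawn as the C4a=C8a isomer shared by both rings, which removes the provisional C4a centre and leaves C5 untouched.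

Step 9
Reactants: 16 (5S)-5-[(5R)-5-(tert-butyldimethylsilyloxy)octyl]-3,4,5,6,7,8-hexahydroquinolin-2(1H)-one
Product: 17 (4aS,5S,8aR)-5-[(5R)-5-(tert-butyldimethylsilyloxy)octyl]octahydroquinolin-2(1H)-one
Conditions: H2 (50 bar), 10 % Pd/C, EtOAc, 50 °C
Reagents that add atoms: none
Why: In this heterogeneous syn hydrogenation the C5 chain, held pseudoaxial by A(1,2) strain with C4, should block one face of the tetrasubstituted enamide, so both hydrogens arrive anti to it and give the cis ring fusion with H4a, H5 and H8a on one face.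

Step 10
Reactants: 17 (4aS,5S,8aR)-5-[(5R)-5-(tert-butyldimethylsilyloxy)octyl]octahydroquinolin-2(1H)-one
Product: 18 tert-butyl (4aS,5S,8aR)-5-[(5R)-5-(tert-butyldimethylsilyloxy)octyl]-2-oxooctahydroquinoline-1(2H)-carboxylate
Conditions: Boc2O, Et3N, DMAP, CH2Cl2, rt
Reagents that add atoms: di-tert-butyl dicarbonate, CC(C)(C)OC(=O)OC(=O)OC(C)(C)C
Why: DMAP-catalysed N-acylation of the lactam with Boc2O gives the imide, which makes C3 easy to enolise and supplies the carbamate that later fixes the ring conformation through A(1,3) strain.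

Step 11
Reactants: 18 tert-butyl (4aS,5S,8aR)-5-[(5R)-5-(tert-butyldimethylsilyloxy)octyl]-2-oxooctahydroquinoline-1(2H)-carboxylate
Product: 20 tert-butyl (4aS,5S,8aR)-5-[(5R)-5-(tert-butyldimethylsilyloxy)octyl]-2-[(diphenoxyphosphoryl)oxy]-4a,5,6,7,8,8a-hexahydroquinoline-1(4H)-carboxylate, via potassium enolate 19 (not isolated)
Conditions: KN(SiMe3)2, THF, −78 °C; then (PhO)2P(O)Cl, −78 °C
Reagents that add atoms: diphenyl chlorophosphate, O=P(Cl)(Oc1ccccc1)Oc1ccccc1
Why: O-phosphorylation of the imide enolate gives the lactam-derived ketene aminal phosphate, a standard cross-coupling handle, and no stereocentre is at risk because H8a is not acidic.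

Step 12
Reactants: 20 tert-butyl (4aS,5S,8aR)-5-[(5R)-5-(tert-butyldimethylsilyloxy)octyl]-2-[(diphenoxyphosphoryl)oxy]-4a,5,6,7,8,8a-hexahydroquinoline-1(4H)-carboxylate
Product: 21 tert-butyl (4aS,5S,8aR)-5-[(5R)-5-(tert-butyldimethylsilyloxy)octyl]-2-methyl-4a,5,6,7,8,8a-hexahydroquinoline-1(4H)-carboxylate
Conditions: MeZnCl (2 M in THF), Pd(PPh3)4 (5 mol %), THF, 50 °C
Reagents that add atoms: methylzinc chloride, C[Zn]Cl
Why: In this Negishi coupling, oxidative addition of zerovalent palladium into the C2–O bond of the enol phosphate, transmetallation from methylzinc chloride and reductive elimination install the C2 methyl group without touching the carbamate or the silyl ether.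

Step 13
Reactants: 21 tert-butyl (4aS,5S,8aR)-5-[(5R)-5-(tert-butyldimethylsilyloxy)octyl]-2-methyl-4a,5,6,7,8,8a-hexahydroquinoline-1(4H)-carboxylate
Product: 23 tert-butyl (2S,3R,4aS,5S,8aR)-5-[(5R)-5-(tert-butyldimethylsilyloxy)octyl]-3-hydroxy-2-methyloctahydroquinoline-1(2H)-carboxylate, via C3 alkylborane 22 (not isolated)
Conditions: BH3·SMe2, THF, 0 °C → rt; then NaOH, H2O2, H2O, 0 °C
Reagents that add atoms: hydrogen peroxide, OO
Why: Hydroboration–oxidation of the enecarbamate places boron at C3 (β to nitrogen and the less substituted carbon) and hydrogen at C2 in a syn addition from the convex face (the face of H4a and H8a, opposite the axial C8a–C8 bond enforced by A(1,3) strain with the Boc group), and oxidation with retention gives 2S,3R with H2 and O3 cis and the methyl trans to oxygen.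

Step 14
Reactants: 23 tert-butyl (2S,3R,4aS,5S,8aR)-5-[(5R)-5-(tert-butyldimethylsilyloxy)octyl]-3-hydroxy-2-methyloctahydroquinoline-1(2H)-carboxylate; 24 (2E,4E)-octa-2,4-dienoic acid
Product: 26 tert-butyl (2S,3R,4aS,5S,8aR)-5-[(5R)-5-(tert-butyldimethylsilyloxy)octyl]-2-methyl-3-[(2E,4E)-octa-2,4-dienoyloxy]octahydroquinoline-1(2H)-carboxylate, via mixed anhydride 25 (not isolated)
Conditions: 24, 2,4,6-Cl3C6H2COCl, Et3N, THF, rt; then 23, DMAP, toluene, rt → 40 °C
Reagents that add atoms: none
Why: In this Yamaguchi esterification the mixed anhydride acylates the hindered secondary alcohol under DMAP catalysis near room temperature, where the 2E,4E diene should not isomerise and the Boc-protected nitrogen cannot compete.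

Step 15
Reactants: 26 tert-butyl (2S,3R,4aS,5S,8aR)-5-[(5R)-5-(tert-butyldimethylsilyloxy)octyl]-2-methyl-3-[(2E,4E)-octa-2,4-dienoyloxy]octahydroquinoline-1(2H)-carboxylate
Product: 27 lepadin H [(2S,3R,4aS,5S,8aR)-5-[(5R)-5-hydroxyoctyl]-2-methyldecahydroquinolin-3-yl (2E,4E)-octa-2,4-dienoate]
Conditions: TFA–H2O (9:1), CH2Cl2, 0 °C → rt; aq. NaHCO3
Reagents that add atoms: none
Why: Acidolysis removes the Boc group (tert-butyl cation loss and decarboxylation) and hydrolyses the secondary TBS ether in the same operation, while the conjugated ester of a hindered secondary alcohol should withstand aqueous TFA at room temperature.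

**Compound list**

1 | (R)-2-propyloxirane | CCC[C@@H]1CO1 | starting material
2 | allylmagnesium bromide | C=CC[Mg]Br | starting material
3 | (R)-oct-1-en-5-ol | CCC[C@@H](O)CCC=C | intermediate
4 | (R)-5-(tert-butyldimethylsilyloxy)oct-1-ene | CCC[C@@H](O[Si](C)(C)C(C)(C)C)CCC=C | intermediate
5 | 9-[(5R)-5-(tert-butyldimethylsilyloxy)octyl]-9-borabicyclo[3.3.1]nonane | CCC[C@@H](O[Si](C)(C)C(C)(C)C)CCCCB1C2CCCC1CCC2 | intermediate (not isolated)
6 | (R)-5-(tert-butyldimethylsilyloxy)octan-1-ol | CCC[C@@H](O[Si](C)(C)C(C)(C)C)CCCCO | intermediate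
7 | (R)-1-bromo-5-(tert-butyldimethylsilyloxy)octane | CCC[C@@H](O[Si](C)(C)C(C)(C)C)CCCCBr | intermediate
8 | [(5R)-5-(tert-butyldimethylsilyloxy)octyl]magnesium bromide | CCC[C@@H](O[Si](C)(C)C(C)(C)C)CCCC[Mg]Br | intermediate
9 | (1-bromovinyl)trimethylsilane | C=C(Br)[Si](C)(C)C | starting material
10 | [1-(trimethylsilyl)vinyl]magnesium bromide | C=C([Mg]Br)[Si](C)(C)C | intermediate (not isolated)
11 | methyl 2-(trimethylsilyl)acrylate | C=C(C(=O)OC)[Si](C)(C)C | intermediate
12 | cyclohex-2-en-1-one | O=C1C=CCCC1 | starting material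
13 | bromomagnesium (3S)-3-[(5R)-5-(tert-butyldimethylsilyloxy)octyl]cyclohex-1-en-1-olate | Br[Mg]OC1=C[C@@H](CCCC[C@H](O[Si](C)(C)C(C)(C)C)CCC)CCC1 | intermediate (not isolated)
14 | methyl 3-[(1R,2S)-2-[(5R)-5-(tert-butyldimethylsilyloxy)octyl]-6-oxocyclohexyl]-2-(trimethylsilyl)propanoate (either epimer at the silylated carbon) | COC(=O)C([Si](C)(C)C)C[C@@H]1[C@@H](CCCC[C@H](O[Si](C)(C)C(C)(C)C)CCC)CCCC1=O | intermediate (not isolated)
15 | methyl 3-[(1R,2S)-2-[(5R)-5-(tert-butyldimethylsilyloxy)octyl]-6-oxocyclohexyl]propanoate | COC(=O)CC[C@@H]1[C@@H](CCCC[C@H](O[Si](C)(C)C(C)(C)C)CCC)CCCC1=O | intermediate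
16 | (5S)-5-[(5R)-5-(tert-butyldimethylsilyloxy)octyl]-3,4,5,6,7,8-hexahydroquinolin-2(1H)-one | O=C1CCC2=C(N1)CCC[C@@H]2CCCC[C@H](O[Si](C)(C)C(C)(C)C)CCC | intermediate
17 | (4aS,5S,8aR)-5-[(5R)-5-(tert-butyldimethylsilyloxy)octyl]octahydroquinolin-2(1H)-one | O=C1CC[C@H]2[C@@H](CCCC[C@H](O[Si](C)(C)C(C)(C)C)CCC)CCC[C@H]2N1 | intermediate
18 | tert-butyl (4aS,5S,8aR)-5-[(5R)-5-(tert-butyldimethylsilyloxy)octyl]-2-oxooctahydroquinoline-1(2H)-carboxylate | O=C1CC[C@H]2[C@@H](CCCC[C@H](O[Si](C)(C)C(C)(C)C)CCC)CCC[C@H]2N1C(=O)OC(C)(C)C | intermediate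
19 | potassium enolate of 18 (C2–O−, C2=C3) | [K+].[O-]C1=CC[C@H]2[C@@H](CCCC[C@H](O[Si](C)(C)C(C)(C)C)CCC)CCC[C@H]2N1C(=O)OC(C)(C)C | intermediate (not isolated)
20 | tert-butyl (4aS,5S,8aR)-5-[(5R)-5-(tert-butyldimethylsilyloxy)octyl]-2-[(diphenoxyphosphoryl)oxy]-4a,5,6,7,8,8a-hexahydroquinoline-1(4H)-carboxylate | O=P(Oc1ccccc1)(Oc1ccccc1)OC1=CC[C@H]2[C@@H](CCCC[C@H](O[Si](C)(C)C(C)(C)C)CCC)CCC[C@H]2N1C(=O)OC(C)(C)C | intermediate
21 | tert-butyl (4aS,5S,8aR)-5-[(5R)-5-(tert-butyldimethylsilyloxy)octyl]-2-methyl-4a,5,6,7,8,8a-hexahydroquinoline-1(4H)-carboxylate | CC1=CC[C@H]2[C@@H](CCCC[C@H](O[Si](C)(C)C(C)(C)C)CCC)CCC[C@H]2N1C(=O)OC(C)(C)C | intermediate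
22 | C3 alkylborane from 21 (BH2 at C3; H2 and B on the H4a/H8a face) | [BH2][C@@H]1C[C@H]2[C@@H](CCCC[C@H](O[Si](C)(C)C(C)(C)C)CCC)CCC[C@H]2N(C(=O)OC(C)(C)C)[C@H]1C | intermediate (not isolated)
23 | tert-butyl (2S,3R,4aS,5S,8aR)-5-[(5R)-5-(tert-butyldimethylsilyloxy)octyl]-3-hydroxy-2-methyloctahydroquinoline-1(2H)-carboxylate | O[C@@H]1C[C@H]2[C@@H](CCCC[C@H](O[Si](C)(C)C(C)(C)C)CCC)CCC[C@H]2N(C(=O)OC(C)(C)C)[C@H]1C | intermediate
24 | (2E,4E)-octa-2,4-dienoic acid | CCC/C=C/C=C/C(=O)O | starting material
25 | (2E,4E)-octa-2,4-dienoic 2,4,6-trichlorobenzoic anhydride | CCC/C=C/C=C/C(=O)OC(=O)c1c(Cl)cc(Cl)cc1Cl | intermediate (not isolated)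
26 | tert-butyl (2S,3R,4aS,5S,8aR)-5-[(5R)-5-(tert-butyldimethylsilyloxy)octyl]-2-methyl-3-[(2E,4E)-octa-2,4-dienoyloxy]octahydroquinoline-1(2H)-carboxylate | CCC/C=C/C=C/C(=O)O[C@@H]1C[C@H]2[C@@H](CCCC[C@H](O[Si](C)(C)C(C)(C)C)CCC)CCC[C@H]2N(C(=O)OC(C)(C)C)[C@H]1C | intermediate
27 | lepadin H, (2S,3R,4aS,5S,8aR)-5-[(5R)-5-hydroxyoctyl]-2-methyldecahydroquinolin-3-yl (2E,4E)-octa-2,4-dienoate | CCC/C=C/C=C/C(=O)O[C@@H]1C[C@H]2[C@@H](CCCC[C@H](O)CCC)CCC[C@H]2N[C@H]1C | target

**Step count and risks**

Total: 15 steps. Longest linear sequence: 14 steps (steps 1–5 and 7–15, from (R)-2-propyloxirane); step 6 is a one-step side branch.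

Steps most likely to fail:

1. Step 7. The aggregated magnesium enolate may add only sluggishly to the hindered silyl acrylate, so that proton transfer or Peterson-type condensation of the α-silyl ester enolate takes over. Imperfect enantioface selection would also appear as a C5 epimer that is hard to separate. The fallback brings the three-carbon unit in at a lower oxidation level; it sets out from enolate 13, generated as in step 7, and returns at 16. Enolate 13 is alkylated with allyl iodide in the presence of DMPU (−78 → 0 °C) to give (2R,3S)-2-allyl-3-[(5R)-5-(tert-butyldimethylsilyloxy)octyl]cyclohexan-1-one F1. Chemoselective hydroboration of the terminal alkene with dicyclohexylborane and oxidation with NaBO3·4H2O give (2R,3S)-3-[(5R)-5-(tert-butyldimethylsilyloxy)octyl]-2-(3-hydroxypropyl)cyclohexan-1-one F2. TEMPO/PhI(OAc)2 in aqueous MeCN oxidises the primary alcohol to 3-[(1R,2S)-2-[(5R)-5-(tert-butyldimethylsilyloxy)octyl]-6-oxocyclohexyl]propanoic acid F3, which condenses with NH4OAc in refluxing toluene to ene-lactam 16.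

2. Step 9. Reduction of the tetrasubstituted enamide may be slow or incomplete under neutral conditions, a minor C8=C8a isomer that still carries the trans C4a centre may be reduced directly, and the silyl ether may be lost if acid is added to speed the reaction. The fallback takes the protecting group off for the reduction; it sets out from 16 and returns at 17. Bu4NF in THF gives (5S)-5-[(5R)-5-hydroxyoctyl]-3,4,5,6,7,8-hexahydroquinolin-2(1H)-one F4. Hydrogenation over PtO2 in AcOH, where the enamide isomers interconvert through the N-acyliminium ion and reduction occurs anti to the C5 chain, gives (4aS,5S,8aR)-5-[(5R)-5-hydroxyoctyl]octahydroquinolin-2(1H)-one F5. Silylation with TBSCl and imidazole in DMF then returns lactam 17.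

3. Step 12. The ketene aminal phosphate may hydrolyse before or during the coupling, or oxidative addition at the hindered C2–O bond may be slow. The fallback replaces cross-coupling by carbonyl addition; it sets out from 18, bypasses steps 11 and 12, and returns at 21. MeLi in THF at −78 °C opens the N-Boc lactam to tert-butyl N-[(1R,2S,3S)-3-[(5R)-5-(tert-butyldimethylsilyloxy)octyl]-2-(3-oxobutyl)cyclohexyl]carbamate F6. Acid-catalysed cyclodehydration (pyridinium p-toluenesulfonate, toluene, 80 °C, 4 Å molecular sieves) then gives enecarbamate 21.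

**Further compounds**

F1 | step 7 | (2R,3S)-2-allyl-3-[(5R)-5-(tert-butyldimethylsilyloxy)octyl]cyclohexan-1-one | C=CC[C@@H]1[C@@H](CCCC[C@H](O[Si](C)(C)C(C)(C)C)CCC)CCCC1=O
F2 | step 7 | (2R,3S)-3-[(5R)-5-(tert-butyldimethylsilyloxy)octyl]-2-(3-hydroxypropyl)cyclohexan-1-one | OCCC[C@@H]1[C@@H](CCCC[C@H](O[Si](C)(C)C(C)(C)C)CCC)CCCC1=O
F3 | step 7 | 3-[(1R,2S)-2-[(5R)-5-(tert-butyldimethylsilyloxy)octyl]-6-oxocyclohexyl]propanoic acid | OC(=O)CC[C@@H]1[C@@H](CCCC[C@H](O[Si](C)(C)C(C)(C)C)CCC)CCCC1=O
F4 | step 9 | (5S)-5-[(5R)-5-hydroxyoctyl]-3,4,5,6,7,8-hexahydroquinolin-2(1H)-one | O=C1CCC2=C(N1)CCC[C@@H]2CCCC[C@H](O)CCC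
F5 | step 9 | (4aS,5S,8aR)-5-[(5R)-5-hydroxyoctyl]octahydroquinolin-2(1H)-one | O=C1CC[C@H]2[C@@H](CCCC[C@H](O)CCC)CCC[C@H]2N1
F6 | step 12 | tert-butyl N-[(1R,2S,3S)-3-[(5R)-5-(tert-butyldimethylsilyloxy)octyl]-2-(3-oxobutyl)cyclohexyl]carbamate | CC(=O)CC[C@H]1[C@@H](CCCC[C@H](O[Si](C)(C)C(C)(C)C)CCC)CCC[C@H]1NC(=O)OC(C)(C)C
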